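I start from two constants: the first step's rate constant 0.050 M⁻¹ h⁻¹ and the binding constant 2.9 M⁻¹ of E for J.

    G + J ⇌ E + L (K1 = 0.29, k1 = 0.050 M⁻¹ h⁻¹)
    L + J ⇌ E + Q (K2 = 33, k2 = 0.067 M⁻¹ h⁻¹)
    Q + J ⇌ E + D (K3 = 0.72, k3 = 0.030 M⁻¹ h⁻¹)
    E + J ⇌ E.J, settled at all times (K4 = 2.9 M⁻¹)

| flask | G | J | time |
|---|---|---|---|
| Friday's | 0.25 M | 0.620 M | 15 h |
| Saturday's | 0.25 M | 0.940 M | 15 h |
| Tuesday's | 0.25 M | 1.40 M | 15 h |

* part of the G that has reacted at the end, Friday's
* part of the G that has reacted at the end, Saturday's
* part of the G that has reacted at the end, Tuesday's
* what raising the concentration of J from its lowest to its highest value here does to the part of the G that has reacted (changes below 5 percentage points count as none) (no change / it rises / it falls)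

- amounts and yields of E count E.J too
- run time (Friday's): 15 h

**What do you follow?** The decades of G lost: the common logarithm of charged G over G left. In Friday's flask J is charged at 2.48 times the G, so I treat G as pseudo-first-order. Decades are then rate constant times J times time, divided by 2.3. Charged J gives 0.202, a first estimate of 37.2% of Friday's G lost.

**But J doesn't stand still. What does that cost?** Each G lost takes one J in the first step and makes one E. At charged J, a share 64.3% of that E holds a further J. Taking J halfway down that loss, I estimate Friday's mean free J at 0.544 M.

**So what is your figure for Friday's?** With mean free J in place of charged J, Friday's decades of G lost, the rate constant times mean free J times time over 2.3, come to 0.177. That means 33.5% lost.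

**And the other two?** Saturday's gives 0.271 decades, so 46.4% lost. Tuesday's gives 0.409 decades, so 60.9% lost. In my figures the part reacted rises from Friday's to Tuesday's by 27 percentage points.

**Where is this weakest?** I left out the way back of the first step, which returns G, and the second and third steps, which spend more J. So I expect my figures to stand high.

The forecast gives 32%, 44% and 57% for Friday's, Saturday's and Tuesday's flasks, and says of the part reacted that it rises, holding that “more J gives faster G conversion”.

The simulation gives 32.1%, 43.9% and 57.4% in the same order; as for the part reacted between lowest and highest J, it rises by 25 points.

My figures stand above all of these: Friday's flask lost 0.168 decades against my 0.177. In Friday's flask the first step had done half of its turnover up to the asked time by 6.03 h, while free J fell to 74.3% of its charge by 15.0 h. At that time in Friday's flask L was still made 1.85 times faster than used up, each step taken net, and held 24.3% of the G charged, with Q at 7.17% and D at 0.637%.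

Take a neighbour like Friday's but charged with 0.37 M of J. The same reckoning gives 0.106 decades, so 21.6% lost. The computed part reacted in that neighbour is 21.0%.

Its constants were drawn at random within sensible limits; no experiment stands behind them.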